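## Structural features

The target is a germacranolide: a ten-membered carbocycle (C1–C10) trans-fused through C6–C7 to an α-methylene-γ-butyrolactone (O6, C12, C11, C13). The carbocycle holds a C1 ketone whose α-carbon C10 is fully substituted (CH3, OAc) and whose β-carbon C3 is a free carbinol, so C1 belongs both to an α-acyloxy ketone and to an aldol; C3 (OH) and C4 (CH3) are vicinal and trans. C6 (lactone O), C7 (H) and C8 (angelate) are contiguous, and C10 lies two atoms beyond C8; in the usual germacranolide orientation (H-7 α) the groups are 3β-OH, 4α-CH3, 6α-O, 8α-O and 10α-OAc, that is (3S,4S,6R,7S,8S,10R). Fragile elements are the β-hydroxy ketone (dehydration, retro-aldol), the tertiary α-acetoxy ketone (acyl shift once C1 is a carbinol), the exo-methylene lactone (conjugate addition), the angelate (Z to E isomerisation), and the pair O6/O8, either of which can carry the lactone. The real difficulty is the medium ring together with stereocontrol on it: C8 and the quaternary C10 are 1,3-related across a methylene, and H-7 must be trans to both H-6 and H-8. The key step exploits the array C1(=O)–C10(CH3)(O)–C9H2–C8(O): a ketone enolised only toward C10, with a C8–C9 bond two atoms away, is what an oxy-Cope rearrangement leaves when an isopropenyl group (C9, C10, C14) on the carbinol carbon C1 and an alkoxyvinyl group (C7, C8) on C6 of a six-membered ring A (C1–C6) trade the C1–C6 bond for C8–C9. Ring A already contains C3 and C4, so these two centres can be set on a cyclohexane before the ring is expanded.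

## Logic of the disconnections

31 to 30: the O3–Si bond is cut last. The free β-hydroxy ketone is the most fragile array, so it is unmasked in the final step; this demands a non-basic desilylation.

30 to 29 to 28 to 27: the C10 O–acetyl bond, the C1 carbonyl and the C1,C10 acetonide are taken back in turn. C1 stays a protected carbinol while enolates are in use, and the acetate is added only once C1 is a ketone, because a tertiary acetate next to a free C1 hydroxyl would migrate. The forward steps must oxidise a secondary alcohol beside a tertiary one and acylate a tertiary alcohol without harming the angelate.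

27 to 26: the C8 O–acyl bond is cut. The angelate is added after the last strong-base step; the esterification must acylate a hindered alcohol without Z to E isomerisation.

26 to 23: the C11=C13 bond is cut (Mannich methylenation). The lactone enolate must be formed without letting a C8 alkoxide capture the lactone carbonyl.

23 to 22 to 21 to 19: the C7–H bond is cut by going back to the C7=C11 butenolide. This frees C7 from the way the olefin was first functionalised: hydrogen can be delivered from the face of the C8 hydroxyl, which is the face needed for the trans lactone. The demand is a free O8 and a catalyst that obeys the hydroxyl.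

19 to 17 to 16 to 15 to 14: the C12–O6 lactone bond (oxidative lactonisation of a 1,4-diol) and the C6–O bond (hydroboration of C6=C7) are cut, leading to the rearranged ketone 14. With O8 still benzylated only O6 can lactonise. The forward hydroboration must place oxygen on the outer face of the E olefin, and C1 has to be reduced and masked.

14 to 12 (key): C8–C9 is cut, C1–C6 reconnected and the C10 oxygen removed. The ten-membered ring and the C8 and C10 centres collapse to a 1,2-dialkenylcyclohexanol. The forward step needs a chair transition state, an E enol ether and oxidation of the enolate before it can equilibrate. A cis-dialkenyl cyclohexanol, which would give the Z olefin, is not used. With 3S-silyloxy and 4S-methyl on ring A, its productive chair would need isopropenyl, silyloxy and methyl all axial, and it is also the minor product of addition to the α-alkenyl ketone. The trans isomer 12 rearranges through its ground-state chair and gives the E olefin 14, with C8 and C10 in the required sense.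

12 to 11: the C1–C10 bond is cut (isopropenyl addition). Equatorial attack is needed and enolisation must be avoided.

11 to 6 + 10: the C6–C7 bond is cut (enolate alkenylation). This is the convergent junction; it needs the C6 enolate and retention of the bromide geometry.

10 to 9 to 8 to 7: the vinylic C–O bond and the two carbon–halogen bonds lead back to a terminal alkyne. Anti addition followed by substitution with retention fixes the E enol ether.

6 to 5 to 4 to 3 to 2 to 1: the C3–O and C4–H bonds come from asymmetric hydroboration of the alkene left by Birch reduction and ketalisation of an anisole. Ring A and its two stereocentres then cost five steps from an aromatic feedstock.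

## Other disconnections considered

Alternative 1: the cut is C1–C2 together with O–C3, leading to the isoxazoline-bridged core A1. In the forward sense the open-chain aldoxime A2 is oxidised (aqueous NaOCl, high dilution) to a nitrile oxide that adds to the terminal C2=C3 alkene; later N–O reduction reveals the C1 ketone and C3 hydroxyl. In its favour, the lactone with C6, C7 and C8 and the quaternary C10 are built on a small, rigid unit before ring closure, and the aldol appears without any redox change at C1. On both points it is better than the chosen plan, which sets C6 and C7 on a macrocycle and reduces and reoxidises C1. Against it here: a ten-membered carbocycle must be closed by a bimolecular-type cycloaddition that competes with dimerisation to the furoxan and pays the transannular strain; the bridged regiochemistry (carbon to the terminal C2) is not assured for a medium ring; and C3 rests on 1,2-induction from the C4 methyl only. Mechanistically a kinetically controlled [3+2] closure is weaker in stereochemical transmission than a chair sigmatropic shift. In step economy A2 needs five stereocentres set on a chain, so the sequence is expected to be no shorter.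

Alternative 2: the cut is C7–C8, leading to the ten-membered homoallylic alcohol A3. In the forward sense tin–lithium exchange in the thirteen-membered α-stannyl allylic ether A4 triggers a [2,3]-Wittig shift that forms C7–C8, breaks O–C13 and unveils the C11=C13 methylene. In its favour, the medium ring is made by ring contraction and not by direct closure (equal to the chosen plan in this respect), and the exocyclic methylene arrives in the same step (better than the separate Mannich methylenation). Against it here: both C7 and C8 arise from a flexible thirteen-membered transition state whose outcome depends on the olefin geometry and on the configuration of the stannylated carbon; the α-alkoxy organolithium may also undergo a [1,2] shift. The chosen plan derives C8 from a chair and sets C7 by a directed hydrogenation, which is easier to defend. In step economy A4 must already carry C1, C3, C4, C6 and C10, and the late α-ketol chemistry is the same as in the chosen plan, so the route is expected to be longer.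

Alternative 3: the cut is C1–C10, leading to the C1,C10-diol A5. In the forward sense SmI2 couples the C1 aldehyde with the C10 methyl ketone of the keto aldehyde A6, forming the most hindered bond and the quaternary carbinol at once. In its favour, it is convergent, the lactone triad is fixed on a five-membered ring before cyclisation (better than macrocyclic control), and the end-game of C1 oxidation and C10 acetylation is the same as in the chosen plan (equal). Against it here: a ten-membered pinacol closure carries the full entropic and transannular cost that the ring expansion avoids; the face of C10 relative to C8 is not predictable; and both ketyl partners have β-oxygen substituents (O3 for the aldehyde, O8 for the ketone) that can be eliminated after electron transfer. The step count is comparable to the chosen plan.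

Key step: step 11

Remarks on the chemistry (assumptions):
- Germacrane numbering is used throughout (ring A = C1–C6); α/β refer to the usual germacranolide drawing with H-7 α.
- The rearrangement substrate is the trans-1,2-dialkenyl cyclohexanol 12, so the ring-expanded ketone 14 is the E olefin; C7 is set later by directed hydrogenation, not by the olefin geometry.
- The C1 carbinol created in step 12 is temporary; both epimers are carried on and C1 is left unspecified in the SMILES of 15–28.
- Conjugate bases of a reactant (alkoxides, lithium enolates) are treated as activated forms of that reactant and are not numbered; the rearranged enolate 13 is numbered.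
- Monoisopinocampheylborane from (+)-α-pinene is assumed to be the antipode that gives the (7S,8S) alcohol, by analogy with 1-methylcyclohexene giving (1S,2S)-trans-2-methylcyclohexanol.
- O3 carries the triisopropylsilyl group and O12 the tert-butyldimethylsilyl group, so that the primary ether can be cleaved selectively and the group β to the C1 oxygen resists migration.

## Steps

Step 1
Reactants: 1 4-methylanisole
Product: 2 1-methoxy-4-methylcyclohexa-1,4-diene
Conditions: Li, NH3 (l), t-BuOH, THF, −78 to −33 °C
Reagents that add atoms: none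
Why: Birch reduction of an anisole gives the 1,4-diene with the methoxy and methyl groups on the two remaining double bonds; no stereocentre is formed.

Step 2
Reactants: 2 1-methoxy-4-methylcyclohexa-1,4-diene
Product: 3 8-methyl-1,4-dioxaspiro[4.5]dec-7-ene
Conditions: HOCH2CH2OH, p-TsOH (cat.), CH2Cl2, 25 °C
Reagents that add atoms: ethylene glycol, OCCO
Why: Acid-catalysed transketalisation of the enol ether is faster than migration of the trisubstituted alkene into conjugation, so the β,γ-unsaturated ketal is obtained; no stereocentre is formed.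

Step 3
Reactants: 3 8-methyl-1,4-dioxaspiro[4.5]dec-7-ene
Product: 4 (7S,8S)-8-methyl-1,4-dioxaspiro[4.5]decan-7-ol
Conditions: IpcBH2 [from (+)-α-pinene], Et2O, −25 °C; then NaOH (aq), H2O2
Reagents that add atoms: hydrogen peroxide, OO
Why: Asymmetric hydroboration–oxidation of a trisubstituted cycloalkene: boron adds to the less substituted carbon and H and B add syn, which fixes the trans hydroxyl/methyl pair (C3, C4), while the chiral borane chooses the alkene face. The crystalline dialkylborane can be recrystallised before oxidation to raise the enantiomeric purity.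

Step 4
Reactants: 4 (7S,8S)-8-methyl-1,4-dioxaspiro[4.5]decan-7-ol
Product: 5 (7S,8S)-8-methyl-7-(triisopropylsilyloxy)-1,4-dioxaspiro[4.5]decane
Conditions: i-Pr3SiOTf, 2,6-lutidine, CH2Cl2, 0 °C
Reagents that add atoms: triisopropylsilyl trifluoromethanesulfonate, CC(C)[Si](C(C)C)(C(C)C)OS(=O)(=O)C(F)(F)F
Why: Silylation of a secondary alcohol with a silyl triflate and a hindered base; the bulky group resists migration toward the C1 oxygen under KH and survives buffered fluoride and mild acid later.

Step 5
Reactants: 5 (7S,8S)-8-methyl-7-(triisopropylsilyloxy)-1,4-dioxaspiro[4.5]decane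
Product: 6 (3S,4S)-4-methyl-3-(triisopropylsilyloxy)cyclohexan-1-one
Conditions: PPTS, acetone–H2O, 60 °C
Reagents that add atoms: water, O
Why: Acid-catalysed ketal hydrolysis; the β-silyloxy ketone is stable to weak acid and no stereocentre is touched.

Step 6
Reactants: 7 but-3-yn-1-ol
Product: 8 (but-3-yn-1-yloxy)(tert-butyl)dimethylsilane
Conditions: t-BuMe2SiCl, imidazole, CH2Cl2, 25 °C
Reagents that add atoms: tert-butyldimethylsilyl chloride, CC(C)(C)[Si](C)(C)Cl
Why: Standard silylation of a primary alcohol; this ether can later be cleaved in the presence of the secondary triisopropylsilyl ether.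

Step 7
Reactants: 8 (but-3-yn-1-yloxy)(tert-butyl)dimethylsilane
Product: 9 (E)-[(3-bromo-4-iodobut-3-en-1-yl)oxy](tert-butyl)dimethylsilane
Conditions: IBr, CH2Cl2, −78 °C
Reagents that add atoms: iodine monobromide, BrI
Why: Electrophilic anti addition of IBr to a terminal alkyne puts iodine on the terminal carbon and bromide on the internal one, giving the E dihalide and so fixing the later enol ether geometry.

Step 8
Reactants: 9 (E)-[(3-bromo-4-iodobut-3-en-1-yl)oxy](tert-butyl)dimethylsilane
Product: 10 (E)-{[3-bromo-4-(4-methoxybenzyloxy)but-3-en-1-yl]oxy}(tert-butyl)dimethylsilane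
Conditions: 4-MeOC6H4CH2OH, CuI (10 mol%), 3,4,7,8-tetramethyl-1,10-phenanthroline, Cs2CO3, toluene, 80 °C
Reagents that add atoms: 4-methoxybenzyl alcohol, COc1ccc(CO)cc1
Why: Copper-catalysed Ullmann-type C–O coupling of an alkenyl iodide with a primary alcohol proceeds with retention of olefin geometry. The terminal C–I bond reacts in preference to the hindered internal C–Br bond, so oxygen ends trans to bromine.

Step 9
Reactants: 6 (3S,4S)-4-methyl-3-(triisopropylsilyloxy)cyclohexan-1-one; 10 (E)-{[3-bromo-4-(4-methoxybenzyloxy)but-3-en-1-yl]oxy}(tert-butyl)dimethylsilane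
Product: 11 (2S,4S,5S)-2-[(E)-4-(tert-butyldimethylsilyloxy)-1-(4-methoxybenzyloxy)but-1-en-2-yl]-4-methyl-5-(triisopropylsilyloxy)cyclohexan-1-one
Conditions: LiN(SiMe3)2 (2.1 equiv), THF, −78 °C; 10, Pd2(dba)3 (cat.), P(t-Bu)3, −78 to 25 °C; AcOH, −78 °C
Reagents that add atoms: none
Why: Palladium-catalysed α-alkenylation of a ketone enolate with an alkenyl bromide; kinetic deprotonation of the 3-silyloxy ketone occurs at C6, away from the oxygenated carbon, and coupling retains the bromide geometry. The second equivalent of base turns the more acidic product into its dienolate, whose α-protonation from the axial direction places the alkenyl group equatorial at C6 (cis to the C4 methyl), which is also the thermodynamically preferred epimer.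

Step 10
Reactants: 11 (2S,4S,5S)-2-[(E)-4-(tert-butyldimethylsilyloxy)-1-(4-methoxybenzyloxy)but-1-en-2-yl]-4-methyl-5-(triisopropylsilyloxy)cyclohexan-1-one
Product: 12 (1S,2S,4S,5S)-2-[(E)-4-(tert-butyldimethylsilyloxy)-1-(4-methoxybenzyloxy)but-1-en-2-yl]-4-methyl-1-(prop-1-en-2-yl)-5-(triisopropylsilyloxy)cyclohexan-1-ol (trans-1,2-dialkenyl, hydroxyl axial)
Conditions: CH2=C(CH3)MgBr, CeCl3, THF, −78 °C; NH4Cl (aq)
Reagents that add atoms: isopropenylmagnesium bromide, C=C(C)[Mg]Br
Why: 1,2-Addition of an organocerium reagent, which suppresses enolisation of the acidic α-alkenyl ketone. Attack along the equatorial trajectory of the all-equatorial chair gives the axial tertiary alcohol with the two alkenyl groups trans-diequatorial; C1 is set by the resident C6 centre.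

Step 11
Reactants: 12 (1S,2S,4S,5S)-2-[(E)-4-(tert-butyldimethylsilyloxy)-1-(4-methoxybenzyloxy)but-1-en-2-yl]-4-methyl-1-(prop-1-en-2-yl)-5-(triisopropylsilyloxy)cyclohexan-1-ol
Product: 14 (6E)-10α-hydroxy-8α-(4-methoxybenzyloxy)-4α,10β-dimethyl-7-[2-(tert-butyldimethylsilyloxy)ethyl]-3β-(triisopropylsilyloxy)cyclodec-6-en-1-one (3S,4S,8S,10R), via potassium enolate 13 (not isolated)
Conditions: KH, 18-crown-6, THF, 0 to 25 °C; then −78 °C, 2-(phenylsulfonyl)-3-phenyloxaziridine; NH4Cl (aq)
Reagents that add atoms: 2-(phenylsulfonyl)-3-phenyloxaziridine, O=S(=O)(c1ccccc1)N1OC1c1ccccc1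
Why: KH with the crown ether gives the potassium alkoxide of 12, whose 1,5-diene (C9=C10–C1–C6–C7=C8) undergoes an alkoxide-accelerated [3,3] shift: C8–C9 forms as C1–C6 breaks, and the ten-membered ring arises by four-atom expansion of ring A through a bicyclic chair transition state, not by exo or endo closure of a chain. The closest known reaction type is the anionic oxy-Cope rearrangement of trans-1,2-dialkenylcyclohexanols to (E)-cyclodec-5-enones, followed by oxidation of the regiodefined enolate with an N-sulfonyloxaziridine. The reacting chair is the ground-state chair of ring A: both ring bonds (C1–C2 and C6–C5), the C3 silyloxy and the C4 methyl are equatorial and only the alkoxide is axial, which gives the E C6=C7 olefin and the enolate 13 with C2 trans to C9. C8 is controlled by the E enol ether, which places the benzyloxy group pseudoequatorial on a chair whose sense is fixed by C1 and C6, giving 8S (8α-O). C10 is controlled by the conformation in which 13 is born: its inner face is shielded transannularly by the C6=C7 unit, so oxygen transfer to the outer face gives 10R (10α-OH). The step needs chair over boat (secured by the diequatorial dialkenyl arrangement), enolate regiochemistry toward C10 only (secured by oxidising at −78 °C as soon as the shift is complete), and no loss of the C3 silyloxy group (secured as long as the enolate does not equilibrate toward C2).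

Step 12
Reactants: 14 (6E)-10α-hydroxy-8α-(4-methoxybenzyloxy)-4α,10β-dimethyl-7-[2-(tert-butyldimethylsilyloxy)ethyl]-3β-(triisopropylsilyloxy)cyclodec-6-en-1-one
Product: 15 8α-(4-methoxybenzyloxy)-4α,10β-dimethyl-7α-[2-(tert-butyldimethylsilyloxy)ethyl]-3β-(triisopropylsilyloxy)cyclodecane-1ξ,6α,10α-triol (H-7β)
Conditions: BH3·THF (excess), THF, 0 to 25 °C; then NaOH (aq), H2O2, 0 °C
Reagents that add atoms: hydrogen peroxide, OO
Why: Borane reduces the C1 ketone and hydroborates the trisubstituted E olefin with boron on the less substituted C6; oxidation with retention gives the C6 alcohol. Approach on the exposed outer face of the E-cyclodecene, anti to the C8–C9 bond (the same face is favoured by allylic strain control from C8), sets C6 as required; C7 (corrected in step 18) and the C1 carbinol are temporary centres.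

Step 13
Reactants: 15 8α-(4-methoxybenzyloxy)-4α,10β-dimethyl-7α-[2-(tert-butyldimethylsilyloxy)ethyl]-3β-(triisopropylsilyloxy)cyclodecane-1ξ,6α,10α-triol
Product: 16 1,10-O-isopropylidene derivative of 15 (C6 hydroxyl free)
Conditions: Me2C(OMe)2, PPTS, CH2Cl2, 25 °C
Reagents that add atoms: 2,2-dimethoxypropane, COC(C)(C)OC
Why: Acid-catalysed acetonide formation selects the vicinal C1,C10-diol (five-membered dioxolane) over the isolated C6 hydroxyl and masks C1 and C10 through the enolate steps.

Step 14
Reactants: 16 1,10-O-isopropylidene derivative of 15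
Product: 17 6α,12-diol (16 without the tert-butyldimethylsilyl group)
Conditions: HF·pyridine, pyridine, THF, 0 °C
Reagents that add atoms: none
Why: Pyridine-buffered HF·pyridine cleaves a primary tert-butyldimethylsilyl ether much faster than a hindered secondary triisopropylsilyl ether and leaves the acetonide intact.

Step 15
Reactants: 17 6α,12-diol
Product: 19 cis-fused 12,6α-olide (H-6β, H-7β) with 1,10-O-isopropylidene, 8α-(4-methoxybenzyloxy) and 3β-(triisopropylsilyloxy) groups, via lactol 18 (not isolated)
Conditions: TEMPO (cat.), PhI(OAc)2, CH2Cl2, 25 °C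
Reagents that add atoms: none
Why: Oxoammonium oxidation of a 1,4-diol: the primary alcohol is oxidised selectively, the aldehyde closes onto the C6 hydroxyl and the lactol is oxidised to the γ-lactone. With O8 still benzylated only the 12,6-olide can form.

Step 16
Reactants: 19 cis-fused 12,6α-olide
Product: 21 7(11)-en-12,6α-olide (butenolide) with 8α-(4-methoxybenzyloxy) group, via selenide 20 (not isolated)
Conditions: LiN(iPr)2, THF, −78 °C; PhSeBr; then H2O2 (30%), pyridine, CH2Cl2, 0 to 25 °C
Reagents that add atoms: none
Why: α-Selenenylation of the lactone enolate from the convex face (cis to H-7) and selenoxide syn elimination toward C7, the only β-hydrogen, give the butenolide. The wrongly configured C7 centre is thereby erased.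

Step 17
Reactants: 21 7(11)-en-12,6α-olide with 8α-(4-methoxybenzyloxy) group
Product: 22 8α-hydroxy-7(11)-en-12,6α-olide
Conditions: DDQ, CH2Cl2–pH 7 buffer, 0 °C
Reagents that add atoms: none
Why: Oxidative cleavage of a p-methoxybenzyl ether by DDQ through the benzylic oxocarbenium ion; silyl ether, acetonide and the electron-poor butenolide are inert.

Step 18
Reactants: 22 8α-hydroxy-7(11)-en-12,6α-olide
Product: 23 trans-fused 8α-hydroxy-12,6α-olide (H-6β, H-7α)
Conditions: [Ir(cod)(PCy3)(py)]PF6 (10 mol%), H2 (1 atm), CH2Cl2, 25 °C
Reagents that add atoms: none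
Why: Hydroxyl-directed homogeneous hydrogenation with a cationic iridium catalyst: coordination to the C8 hydroxyl delivers H2 to the butenolide face on which that hydroxyl lies. This is the face opposite to H-6, so the trans-fused lactone with the required C7 configuration results.

Step 19
Reactants: 23 trans-fused 8α-hydroxy-12,6α-olide
Product: 26 8α-hydroxy-11(13)-en-12,6α-olide (α-methylene lactone; 1,10-O-isopropylidene, 3β-triisopropylsilyloxy), via trimethylsilyl ether 24 (not isolated), via Mannich base 25 (not isolated)
Conditions: Me3SiCl, imidazole, CH2Cl2, 0 °C; LiN(iPr)2, THF, −78 °C; (CH2=NMe2)I, −78 to 0 °C; MeI, MeOH; NaHCO3 (aq); citric acid (aq)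
Reagents that add atoms: N,N-dimethylmethyleneiminium iodide (Eschenmoser's salt), C=[N+](C)C.[I-]
Why: Mannich methylenation of the lactone enolate, then quaternisation and β-elimination of trimethylamine. Transient O-silylation of C8 prevents alkoxide-induced translactonisation to the 12,8-olide; the silyl ether is lost in the methanolic and acidic work-up.

Step 20
Reactants: 26 8α-hydroxy-11(13)-en-12,6α-olide
Product: 27 8α-angeloyloxy-11(13)-en-12,6α-olide (1,10-O-isopropylidene, 3β-triisopropylsilyloxy)
Conditions: angelic acid, 2,4,6-Cl3C6H2COCl, Et3N, toluene, 25 °C; then 26, 80 °C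
Reagents that add atoms: angelic acid, C/C=C(/C)C(=O)O
Why: Yamaguchi esterification through the mixed 2,4,6-trichlorobenzoic anhydride without a nucleophilic amine catalyst acylates hindered secondary alcohols while preserving the Z geometry of the angelate; no stereocentre is affected.

Step 21
Reactants: 27 8α-angeloyloxy-11(13)-en-12,6α-olide acetonide
Product: 28 8α-angeloyloxy-1ξ,10α-dihydroxy-3β-(triisopropylsilyloxy)-11(13)-en-12,6α-olide
Conditions: AcOH–H2O–THF, 45 °C
Reagents that add atoms: none
Why: Acid-catalysed acetonide hydrolysis; the silyl ether, the esters and the α-methylene lactone tolerate aqueous acetic acid.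

Step 22
Reactants: 28 8α-angeloyloxy-1ξ,10α-dihydroxy-3β-(triisopropylsilyloxy)-11(13)-en-12,6α-olide
Product: 29 8α-angeloyloxy-10α-hydroxy-1-oxo-3β-(triisopropylsilyloxy)-11(13)-en-12,6α-olide
Conditions: Dess–Martin periodinane, NaHCO3, CH2Cl2, 0 to 25 °C
Reagents that add atoms: none
Why: Dess–Martin oxidation converts the secondary C1 carbinol (either epimer) into the ketone; the tertiary C10 alcohol cannot be oxidised.

Step 23
Reactants: 29 8α-angeloyloxy-10α-hydroxy-1-oxo-3β-(triisopropylsilyloxy)-11(13)-en-12,6α-olide
Product: 30 10α-acetoxy-8α-angeloyloxy-1-oxo-3β-(triisopropylsilyloxy)-11(13)-en-12,6α-olide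
Conditions: Ac2O, Sc(OTf)3 (cat.), MeCN, −20 °C
Reagents that add atoms: acetic anhydride, CC(=O)OC(C)=O
Why: Lewis-acid-catalysed acylation of a tertiary alcohol with acetic anhydride; it is preferred to amine catalysis, which is slow at this centre and could isomerise the angelate or eliminate the β-silyloxy group.

Step 24
Reactants: 30 10α-acetoxy-8α-angeloyloxy-1-oxo-3β-(triisopropylsilyloxy)-11(13)-en-12,6α-olide
Product: 31 target, 10α-acetoxy-8α-angeloyloxy-3β-hydroxy-4α-methyl-1-oxogermacr-11(13)-en-12,6α-olide (3S,4S,6R,7S,8S,10R)
Conditions: HF·pyridine, THF, 25 °C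
Reagents that add atoms: none
Why: Fluoride-mediated cleavage of the last silyl ether under weakly acidic conditions, which do not provoke retro-aldol cleavage or dehydration of the β-hydroxy ketone and leave the esters and the α-methylene lactone untouched.

## Compound list

1 | 4-methylanisole | COc1ccc(C)cc1 | starting material
2 | 1-methoxy-4-methylcyclohexa-1,4-diene | COC1=CCC(C)=CC1 | intermediate
3 | 8-methyl-1,4-dioxaspiro[4.5]dec-7-ene | CC1=CCC2(CC1)OCCO2 | intermediate
4 | (7S,8S)-8-methyl-1,4-dioxaspiro[4.5]decan-7-ol | O1CCOC12C[C@H](O)[C@@H](C)CC2 | intermediate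
5 | (7S,8S)-8-methyl-7-(triisopropylsilyloxy)-1,4-dioxaspiro[4.5]decane | O1CCOC12C[C@H](O[Si](C(C)C)(C(C)C)C(C)C)[C@@H](C)CC2 | intermediate
6 | (3S,4S)-4-methyl-3-(triisopropylsilyloxy)cyclohexan-1-one | O=C1C[C@H](O[Si](C(C)C)(C(C)C)C(C)C)[C@@H](C)CC1 | intermediate
7 | but-3-yn-1-ol | OCCC#C | starting material
8 | (but-3-yn-1-yloxy)(tert-butyl)dimethylsilane | C#CCCO[Si](C)(C)C(C)(C)C | intermediate
9 | (E)-[(3-bromo-4-iodobut-3-en-1-yl)oxy](tert-butyl)dimethylsilane | I/C=C(/Br)CCO[Si](C)(C)C(C)(C)C | intermediate
10 | (E)-{[3-bromo-4-(4-methoxybenzyloxy)but-3-en-1-yl]oxy}(tert-butyl)dimethylsilane | COc1ccc(CO/C=C(/Br)CCO[Si](C)(C)C(C)(C)C)cc1 | intermediate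
11 | (2S,4S,5S)-2-[(E)-4-(tert-butyldimethylsilyloxy)-1-(4-methoxybenzyloxy)but-1-en-2-yl]-4-methyl-5-(triisopropylsilyloxy)cyclohexan-1-one | O=C1C[C@H](O[Si](C(C)C)(C(C)C)C(C)C)[C@@H](C)C[C@H]1/C(CCO[Si](C)(C)C(C)(C)C)=C/OCc2ccc(OC)cc2 | intermediate
12 | (1S,2S,4S,5S)-2-[(E)-4-(tert-butyldimethylsilyloxy)-1-(4-methoxybenzyloxy)but-1-en-2-yl]-4-methyl-1-(prop-1-en-2-yl)-5-(triisopropylsilyloxy)cyclohexan-1-ol | C=C(C)[C@]1(O)C[C@H](O[Si](C(C)C)(C(C)C)C(C)C)[C@@H](C)C[C@H]1/C(CCO[Si](C)(C)C(C)(C)C)=C/OCc2ccc(OC)cc2 | intermediate
13 | potassium (6E)-cyclodeca-1(10),6-dien-1-olate (enolate of 14 lacking the C10 oxygen; C2 trans to C9) | C[C@H]1C/C=C(CCO[Si](C)(C)C(C)(C)C)/[C@@H](OCc2ccc(OC)cc2)C/C(C)=C(\[O-])C[C@@H]1O[Si](C(C)C)(C(C)C)C(C)C.[K+] | intermediate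
14 | (6E)-10α-hydroxy-8α-(4-methoxybenzyloxy)-4α,10β-dimethyl-7-[2-(tert-butyldimethylsilyloxy)ethyl]-3β-(triisopropylsilyloxy)cyclodec-6-en-1-one | C[C@H]1C/C=C(CCO[Si](C)(C)C(C)(C)C)/[C@@H](OCc2ccc(OC)cc2)C[C@@](C)(O)C(=O)C[C@@H]1O[Si](C(C)C)(C(C)C)C(C)C | intermediate
15 | 8α-(4-methoxybenzyloxy)-4α,10β-dimethyl-7α-[2-(tert-butyldimethylsilyloxy)ethyl]-3β-(triisopropylsilyloxy)cyclodecane-1ξ,6α,10α-triol | C[C@H]1C[C@@H](O)[C@@H](CCO[Si](C)(C)C(C)(C)C)[C@@H](OCc2ccc(OC)cc2)C[C@@](C)(O)C(O)C[C@@H]1O[Si](C(C)C)(C(C)C)C(C)C | intermediate
16 | 1,10-O-isopropylidene derivative of 15 | C[C@H]1C[C@@H](O)[C@@H](CCO[Si](C)(C)C(C)(C)C)[C@@H](OCc2ccc(OC)cc2)C[C@@]3(C)OC(C)(C)OC3C[C@@H]1O[Si](C(C)C)(C(C)C)C(C)C | intermediate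
17 | 6α,12-diol (1,10-O-isopropylidene, 8α-(4-methoxybenzyloxy), 3β-triisopropylsilyloxy) | C[C@H]1C[C@@H](O)[C@@H](CCO)[C@@H](OCc2ccc(OC)cc2)C[C@@]3(C)OC(C)(C)OC3C[C@@H]1O[Si](C(C)C)(C(C)C)C(C)C | intermediate
18 | cis-fused 12,6α-lactol | C1C(O)O[C@@H]2C[C@H](C)[C@@H](O[Si](C(C)C)(C(C)C)C(C)C)CC3OC(C)(C)O[C@]3(C)C[C@H](OCc4ccc(OC)cc4)[C@H]12 | intermediate
19 | cis-fused 12,6α-olide (H-6β, H-7β), 8α-(4-methoxybenzyloxy) | C1C(=O)O[C@@H]2C[C@H](C)[C@@H](O[Si](C(C)C)(C(C)C)C(C)C)CC3OC(C)(C)O[C@]3(C)C[C@H](OCc4ccc(OC)cc4)[C@H]12 | intermediate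
20 | 11-phenylselanyl derivative of 19 | C1([Se]c5ccccc5)C(=O)O[C@@H]2C[C@H](C)[C@@H](O[Si](C(C)C)(C(C)C)C(C)C)CC3OC(C)(C)O[C@]3(C)C[C@H](OCc4ccc(OC)cc4)[C@H]12 | intermediate
21 | 7(11)-en-12,6α-olide (butenolide), 8α-(4-methoxybenzyloxy) | O=C1O[C@@H]2C[C@H](C)[C@@H](O[Si](C(C)C)(C(C)C)C(C)C)CC3OC(C)(C)O[C@]3(C)C[C@H](OCc4ccc(OC)cc4)C2=C1 | intermediate
22 | 8α-hydroxy-7(11)-en-12,6α-olide | O=C1O[C@@H]2C[C@H](C)[C@@H](O[Si](C(C)C)(C(C)C)C(C)C)CC3OC(C)(C)O[C@]3(C)C[C@H](O)C2=C1 | intermediate
23 | trans-fused 8α-hydroxy-12,6α-olide (H-7α) | C1C(=O)O[C@@H]2C[C@H](C)[C@@H](O[Si](C(C)C)(C(C)C)C(C)C)CC3OC(C)(C)O[C@]3(C)C[C@H](O)[C@@H]12 | intermediate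
24 | 8-O-trimethylsilyl ether of 23 | C1C(=O)O[C@@H]2C[C@H](C)[C@@H](O[Si](C(C)C)(C(C)C)C(C)C)CC3OC(C)(C)O[C@]3(C)C[C@H](O[Si](C)(C)C)[C@@H]12 | intermediate
25 | 11-(dimethylaminomethyl) lactone (Mannich base of 24) | C1(CN(C)C)C(=O)O[C@@H]2C[C@H](C)[C@@H](O[Si](C(C)C)(C(C)C)C(C)C)CC3OC(C)(C)O[C@]3(C)C[C@H](O[Si](C)(C)C)[C@@H]12 | intermediate
26 | 8α-hydroxy-11(13)-en-12,6α-olide (1,10-O-isopropylidene, 3β-triisopropylsilyloxy) | C=C1C(=O)O[C@@H]2C[C@H](C)[C@@H](O[Si](C(C)C)(C(C)C)C(C)C)CC3OC(C)(C)O[C@]3(C)C[C@H](O)[C@@H]12 | intermediate
27 | 8α-angeloyloxy-11(13)-en-12,6α-olide (1,10-O-isopropylidene, 3β-triisopropylsilyloxy) | C=C1C(=O)O[C@@H]2C[C@H](C)[C@@H](O[Si](C(C)C)(C(C)C)C(C)C)CC3OC(C)(C)O[C@]3(C)C[C@H](OC(=O)/C(C)=C\C)[C@@H]12 | intermediate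
28 | 8α-angeloyloxy-1ξ,10α-dihydroxy-3β-(triisopropylsilyloxy)-11(13)-en-12,6α-olide | C=C1C(=O)O[C@@H]2C[C@H](C)[C@@H](O[Si](C(C)C)(C(C)C)C(C)C)CC(O)[C@](C)(O)C[C@H](OC(=O)/C(C)=C\C)[C@@H]12 | intermediate
29 | 8α-angeloyloxy-10α-hydroxy-1-oxo-3β-(triisopropylsilyloxy)-11(13)-en-12,6α-olide | C=C1C(=O)O[C@@H]2C[C@H](C)[C@@H](O[Si](C(C)C)(C(C)C)C(C)C)CC(=O)[C@](C)(O)C[C@H](OC(=O)/C(C)=C\C)[C@@H]12 | intermediate
30 | 10α-acetoxy-8α-angeloyloxy-1-oxo-3β-(triisopropylsilyloxy)-11(13)-en-12,6α-olide | C=C1C(=O)O[C@@H]2C[C@H](C)[C@@H](O[Si](C(C)C)(C(C)C)C(C)C)CC(=O)[C@](C)(OC(C)=O)C[C@H](OC(=O)/C(C)=C\C)[C@@H]12 | intermediate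
31 | 10α-acetoxy-8α-angeloyloxy-3β-hydroxy-4α-methyl-1-oxogermacr-11(13)-en-12,6α-olide (3S,4S,6R,7S,8S,10R) | C=C1C(=O)O[C@@H]2C[C@H](C)[C@@H](O)CC(=O)[C@](C)(OC(C)=O)C[C@H](OC(=O)/C(C)=C\C)[C@@H]12 | target

## Step count and least certain steps

Total: 24 steps. Longest linear sequence: 21 steps (steps 1–5 and 9–24 from 4-methylanisole); the alkenyl bromide 10 is made separately in 3 steps (6–8).

Step 11 (key step). The most likely failure is equilibration of the kinetically formed C1–C10 enolate toward C2 by proton transfer inside the medium ring before oxygen is delivered, followed by loss of the C3 silanolate. The enolate may also add to the sulfonylimine released by the oxidant, and the facial selectivity of the hydroxylation rests on a conformational argument only. Fallback, from 12 back to 14: the rearrangement is run as before, but the enolate is quenched at −78 °C with Me3SiCl/Et3N and the trimethylsilyl enol ether F1 is isolated. Rubottom oxidation with one equivalent of m-chloroperbenzoic acid (NaHCO3, CH2Cl2, −40 °C; citric acid work-up) then gives 14, the electron-rich silyl enol ether being epoxidised before the trisubstituted olefin. This separates C–C bond formation from oxidation and removes both the lifetime of the basic enolate and the imine.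

Step 9. The most likely failure is loss of enolate regiochemistry by proton exchange while the electron-rich, hindered bromide adds slowly to zerovalent palladium; the C2 enolate then eliminates the silyloxy group. Over-alkenylation is a second risk. Fallback, from 6 back to 11: kinetic deprotonation (LiN(iPr)2, −78 °C) and Me3SiCl give the silyl enol ether F2, which is coupled with 10 under neutral conditions through the tin enolate formed in situ (Bu3SnF, PdCl2[P(o-tol)3]2, toluene, 100 °C). Brief treatment with Et3N then settles the equatorial C6 epimer.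

Step 12. The most likely failure is addition to the face of the E olefin other than the one assumed, which gives the wrong C6 configuration; slow hydroboration of the hindered trisubstituted olefin is the second risk. Fallback, from 14 back to 21: an anti addition replaces the syn addition, so that oxygen enters on the face opposite to the electrophile. NaBH4 gives the 1,10-diol F3 and Me2C(OMe)2/PPTS its acetonide F4; HF·pyridine frees the primary alcohol F5, and TEMPO/PhI(OAc)2 followed by NaClO2 gives the β,γ-unsaturated acid F6. PhSeCl (CH2Cl2, −78 °C) closes the seleno-lactone F7 with O6 anti to selenium, and H2O2 eliminates the selenoxide toward C11 to give 21. This gives the required C6 configuration exactly when the olefin reacts on the unexpected face, and it bypasses 15–20.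

Step 18. The most likely failure is an insufficient directing effect, because the lactone carbonyl and the acetonide oxygens also bind the metal; hydrogen would then arrive on the less hindered face and give the cis-fused lactone. Low reactivity of the trisubstituted, electron-poor olefin is the second risk. Fallback, from 22 back to 23: a covalent tether replaces coordination. ClSiMe2H/Et3N gives the dimethylsilyl ether F8; intramolecular hydrosilylation (Pt2[(CH2=CHSiMe2)2O]3, toluene, 60 °C) gives the oxasilolane F9, with hydrogen delivered to C7 from the O8 face and silicon on C11. KF/KHCO3 in MeOH then removes silicon from the α-silyl lactone and from O8 to give 23.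

## Further compounds

F1 | step 11 | trimethylsilyl enol ether of the rearranged ketone (C1–O–SiMe3, C1=C10, 6E) | C[C@H]1C/C=C(CCO[Si](C)(C)C(C)(C)C)/[C@@H](OCc2ccc(OC)cc2)C/C(C)=C(\O[Si](C)(C)C)C[C@@H]1O[Si](C(C)C)(C(C)C)C(C)C
F2 | step 9 | (4S,5S)-4-methyl-5-(triisopropylsilyloxy)-1-(trimethylsilyloxy)cyclohex-1-ene | C[Si](C)(C)OC1=CC[C@H](C)[C@@H](O[Si](C(C)C)(C(C)C)C(C)C)C1
F3 | step 12 | (6E)-cyclodec-6-ene-1ξ,10α-diol from reduction of 14 | C[C@H]1C/C=C(CCO[Si](C)(C)C(C)(C)C)/[C@@H](OCc2ccc(OC)cc2)C[C@@](C)(O)C(O)C[C@@H]1O[Si](C(C)C)(C(C)C)C(C)C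
F4 | step 12 | 1,10-O-isopropylidene derivative of F3 | C[C@H]1C/C=C(CCO[Si](C)(C)C(C)(C)C)/[C@@H](OCc2ccc(OC)cc2)C[C@@]3(C)OC(C)(C)OC3C[C@@H]1O[Si](C(C)C)(C(C)C)C(C)C
F5 | step 12 | primary alcohol (F4 without the tert-butyldimethylsilyl group) | C[C@H]1C/C=C(CCO)/[C@@H](OCc2ccc(OC)cc2)C[C@@]3(C)OC(C)(C)OC3C[C@@H]1O[Si](C(C)C)(C(C)C)C(C)C
F6 | step 12 | β,γ-unsaturated carboxylic acid (C12 acid of F5) | C[C@H]1C/C=C(CC(=O)O)/[C@@H](OCc2ccc(OC)cc2)C[C@@]3(C)OC(C)(C)OC3C[C@@H]1O[Si](C(C)C)(C(C)C)C(C)C
F7 | step 12 | 7-phenylselanyl-12,6α-olide (O6 and Se anti) | C1C(=O)O[C@@H]2C[C@H](C)[C@@H](O[Si](C(C)C)(C(C)C)C(C)C)CC3OC(C)(C)O[C@]3(C)C[C@H](OCc4ccc(OC)cc4)[C@@]12[Se]c5ccccc5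
F8 | step 18 | 8-O-dimethylsilyl ether of 22 | O=C1O[C@@H]2C[C@H](C)[C@@H](O[Si](C(C)C)(C(C)C)C(C)C)CC3OC(C)(C)O[C@]3(C)C[C@H](O[SiH](C)C)C2=C1
F9 | step 18 | oxasilolane (Si bridging O8 and C11, H-7α) | C[Si]1(C)O[C@H]2C[C@@]3(C)OC(C)(C)OC3C[C@H](O[Si](C(C)C)(C(C)C)C(C)C)[C@@H](C)C[C@H]4OC(=O)C1[C@H]24
A1 | alternative 1 | isoxazoline-bridged germacranolide core | C1C(=O)O[C@@H]2C[C@H](C)[C@@H]3CC(=NO3)[C@](C)(O[Si](CC)(CC)CC)C[C@H](O[Si](C)(C)C(C)(C)C)[C@@H]12
A2 | alternative 1 | open-chain C1 aldoxime with terminal C2=C3 alkene | C=C[C@@H](C)C[C@H]1OC(=O)C[C@@H]1[C@@H](O[Si](C)(C)C(C)(C)C)C[C@@](C)(O[Si](CC)(CC)CC)C=NO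
A3 | alternative 2 | ten-membered homoallylic alcohol | CC(C)(C)[Si](C)(C)O[C@@H]1C[C@H](C)[C@@H](OCc3ccc(OC)cc3)C[C@@H]2OC(C)(C)O[C@]2(C)C[C@H](O)[C@H]1C(=C)CO[Si](C)(C)C(C)(C)C
A4 | alternative 2 | thirteen-membered α-stannyl allylic ether (C8 and olefin geometry left open) | CC(C)(C)[Si](C)(C)O[C@@H]1C[C@H](C)[C@@H](OCc3ccc(OC)cc3)C[C@@H]2OC(C)(C)O[C@]2(C)CC([Sn](CCCC)(CCCC)CCCC)OCC(CO[Si](C)(C)C(C)(C)C)=C1
A5 | alternative 3 | ten-membered C1,C10-diol | C1C(=O)O[C@@H]2C[C@H](C)[C@@H](OCc3ccc(OC)cc3)C[C@H](O)[C@](C)(O)C[C@H](O[Si](C)(C)C(C)(C)C)[C@@H]12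
A6 | alternative 3 | C1 aldehyde / C10 methyl ketone | O=CC[C@H](OCc2ccc(OC)cc2)[C@@H](C)C[C@H]1OC(=O)C[C@@H]1[C@@H](O[Si](C)(C)C(C)(C)C)CC(C)=O
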